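The bond between C1 of ring B (the central guaiacyl ring) and its benzylic carbinol carbon C7 is the disconnection on which the route rests. In the key step an aryltitanium reagent, made from a ring B bromide that already carries the complete ring A arylglycerol unit, adds to an (R)-2-aryloxy-3-silyloxypropanal that carries the syringaresinol core (rings C and D) and the ring E unit. One operation joins the halves and sets C7 as S. The feature exploited is the C8 stereocentre bearing the ring C aryloxy group next to the carbonyl, which directs a polar Felkin–Anh (7,8-anti, erythro) addition. The same aryl-to-glyceraldehyde logic builds both outer units.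

Key step: step 13

Assumption: the (7R,8S,7′R,8′S) enantiomer of syringaresinol (the levorotatory natural product) and both enantiomers of methyl 2,3-dihydroxypropanoate are taken as purchasable.

Conventions: in each arylglycerol unit C7 is the benzylic carbinol carbon, C8 the aryloxy-bearing carbon and C9 the CH2O carbon. Rings A and E are the terminal 4-hydroxy-3-methoxyphenyl rings, ring B is the central 3-methoxy-4-oxyphenyl ring, and rings C and D are the two 3,5-dimethoxy-4-oxyphenyl rings of the furofuran core, ring C being the one linked to the ring B unit. TIPS = triisopropylsilyl, TBDPS = tert-butyldiphenylsilyl, TBS = tert-butyldimethylsilyl, TES = triethylsilyl.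

Step 1
Reactants: 1 4-bromo-2-methoxyphenol
Product: 2 (4-bromo-2-methoxyphenoxy)triisopropylsilane
Conditions: TIPSCl, imidazole, DMF, rt
Reagents that add atoms: triisopropylsilyl chloride, CC(C)[Si](Cl)(C(C)C)C(C)C
Why: Imidazole-promoted O-silylation of the phenol gives a TIPS ether that should withstand bromine–lithium exchange and falls to fluoride at the end.

Step 2
Reactants: 2 (4-bromo-2-methoxyphenoxy)triisopropylsilane
Product: 4 [3-methoxy-4-(triisopropylsilyloxy)phenyl]titanium triisopropoxide, via aryllithium 3 (not isolated)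
Conditions: nBuLi (1.0 equiv), THF, −78 °C; ClTi(OiPr)3 (1.0 equiv), −78 to 0 °C; solvent changed to toluene, LiCl filtered off under argon; assayed stock solution kept at −20 °C in the dark
Reagents that add atoms: chlorotitanium triisopropoxide, CC(C)O[Ti](Cl)(OC(C)C)OC(C)C
Why: Bromine–lithium exchange gives aryllithium 3, which chlorotitanium triisopropoxide captures by transmetalation, and since aryltitanium triisopropoxides keep under argon in the cold, one assayed batch should serve both aryl additions of the route (steps 6 and 11).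

Step 3
Reactants: 5 methyl (R)-2,3-dihydroxypropanoate
Product: 6 methyl (R)-3-(tert-butyldiphenylsilyloxy)-2-hydroxypropanoate
Conditions: TBDPSCl (1.05 equiv), imidazole, CH2Cl2, 0 °C
Reagents that add atoms: tert-butyldiphenylsilyl chloride, CC(C)(C)[Si](Cl)(c1ccccc1)c1ccccc1
Why: The bulky silyl chloride should silylate the primary hydroxyl selectively and leave the secondary hydroxyl and the stereocentre untouched.

Step 4
Reactants: 1 4-bromo-2-methoxyphenol; 6 methyl (R)-3-(tert-butyldiphenylsilyloxy)-2-hydroxypropanoate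
Product: 7 methyl (S)-2-(4-bromo-2-methoxyphenoxy)-3-(tert-butyldiphenylsilyloxy)propanoate
Conditions: PPh3, DIAD, THF, 0 °C to rt
Reagents that add atoms: none
Why: Mitsunobu reaction, in which the phenoxide displaces the oxyphosphonium group at the carbonyl-activated carbon by SN2 with inversion, so the (R) alcohol should give the (S) aryl ether that becomes C8 of the ring A unit.

Step 5
Reactants: 7 methyl (S)-2-(4-bromo-2-methoxyphenoxy)-3-(tert-butyldiphenylsilyloxy)propanoate
Product: 8 (S)-2-(4-bromo-2-methoxyphenoxy)-3-(tert-butyldiphenylsilyloxy)propanal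
Conditions: iBu2AlH (1.1 equiv), CH2Cl2, −78 °C; MeOH, then aqueous KNaC4H4O6; used crude at once
Reagents that add atoms: none
Why: Partial reduction of the ester, in which the chelated aluminium hemiacetal persists at −78 °C and releases the aldehyde only on work-up, so C8 should not be touched.

Step 6
Reactants: 4 [3-methoxy-4-(triisopropylsilyloxy)phenyl]titanium triisopropoxide; 8 (S)-2-(4-bromo-2-methoxyphenoxy)-3-(tert-butyldiphenylsilyloxy)propanal
Product: 9 (1R,2S)-2-(4-bromo-2-methoxyphenoxy)-3-(tert-butyldiphenylsilyloxy)-1-[3-methoxy-4-(triisopropylsilyloxy)phenyl]propan-1-ol (erythro carbinol)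
Conditions: 4 (1.3 equiv, toluene solution), 8 in THF, −78 to −20 °C; aqueous NH4Cl
Reagents that add atoms: none
Why: The preformed, weakly basic aryltitanium triisopropoxide adds to the aldehyde without chelation (organotitanium 1,2-addition to an alpha-alkoxy aldehyde), so the polar Felkin–Anh transition state (C8–OAr bond anti to the incoming aryl, attack past the C8 hydrogen) should set C7 as R, 7,8-anti, while the ring B bromide of 8 stays untouched because no organolithium is present.

Step 7
Reactants: 9 the erythro carbinol of step 6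
Product: 10 ring B bromide with the complete protected ring A unit: the C7 tert-butyldimethylsilyl ether of 9 with the (1R,2S) configuration retained
Conditions: TBSOTf, 2,6-lutidine, CH2Cl2, −78 to 0 °C
Reagents that add atoms: tert-butyldimethylsilyl trifluoromethanesulfonate, CC(C)(C)[Si](C)(C)OS(=O)(=O)C(F)(F)F
Why: Silyl triflate silylation of the hindered secondary benzylic alcohol removes the only acidic proton before the later bromine–lithium exchange.

Step 8
Reactants: 11 methyl (S)-2,3-dihydroxypropanoate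
Product: 12 methyl (S)-3-(tert-butyldiphenylsilyloxy)-2-hydroxypropanoate
Conditions: TBDPSCl (1.05 equiv), imidazole, CH2Cl2, 0 °C
Reagents that add atoms: tert-butyldiphenylsilyl chloride, CC(C)(C)[Si](Cl)(c1ccccc1)c1ccccc1
Why: Selective silylation of the primary hydroxyl as in step 3, with the stereocentre untouched.

Step 9
Reactants: 13 (7R,8S,7′R,8′S)-syringaresinol, 4,4′-[(1R,3aS,4R,6aS)-tetrahydro-1H,3H-furo[3,4-c]furan-1,4-diyl]bis(2,6-dimethoxyphenol); 12 methyl (S)-3-(tert-butyldiphenylsilyloxy)-2-hydroxypropanoate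
Product: 14 C2-symmetric bis-ester: syringaresinol in which each phenolic oxygen (rings C and D) carries an (R)-1-(methoxycarbonyl)-2-(tert-butyldiphenylsilyloxy)ethyl group
Conditions: 12 (2.6 equiv), PPh3 (3 equiv), DIAD (3 equiv), THF, 0 to 40 °C
Reagents that add atoms: none
Why: Twofold Mitsunobu reaction, in which each 2,6-dimethoxyphenoxide displaces the oxyphosphonium group alpha to the ester by SN2 with inversion, so the (S) alcohol should give the two (R) centres that become C8 of the ring B and ring E units.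

Step 10
Reactants: 14 the bis-ester of step 9
Product: 15 C2-symmetric dialdehyde: syringaresinol in which each phenolic oxygen carries an (R)-1-formyl-2-(tert-butyldiphenylsilyloxy)ethyl group
Conditions: iBu2AlH (2.3 equiv), CH2Cl2, −78 °C; MeOH, then aqueous KNaC4H4O6; used crude at once
Reagents that add atoms: none
Why: Twofold partial ester reduction through aluminium hemiacetals that are stable at −78 °C, as in step 5, which should leave both C8 centres, the silyl ethers and the furofuran untouched.

Step 11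
Reactants: 15 the dialdehyde of step 10; 4 [3-methoxy-4-(triisopropylsilyloxy)phenyl]titanium triisopropoxide
Product: 16 hydroxy aldehyde: the ring C oxygen keeps the (R)-1-formyl-2-(tert-butyldiphenylsilyloxy)ethyl group and the ring D oxygen carries C8 of a (7S,8R) erythro arylglycerol unit that has a free C7–OH, a C9 TBDPS ether and ring E as its TIPS ether
Conditions: 4 (0.85 equiv, toluene solution) added slowly to 15 in THF, −78 to −30 °C; aqueous NH4Cl; unreacted 15 recovered and resubmitted at once
Reagents that add atoms: none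
Why: Because 15 is C2-symmetric either aldehyde gives the same mono-adduct, and the same non-chelation organotitanium 1,2-addition (polar Felkin–Anh) should set C7 of the ring E unit as S, 7,8-anti, while the sub-stoichiometric aryl donor limits the statistically unavoidable double addition.

Step 12
Reactants: 16 the hydroxy aldehyde of step 11
Product: 17 aldehyde carrying the protected ring E unit: the C7 triethylsilyl ether of 16
Conditions: TESCl, imidazole, CH2Cl2, 0 °C; rapid chromatography
Reagents that add atoms: chlorotriethylsilane, CC[Si](Cl)(CC)CC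
Why: Mild O-silylation masks the carbinol proton under conditions too weakly basic to enolise the alpha-aryloxy aldehyde, so C8 of the aldehyde arm should keep its configuration.

Step 13
Reactants: 10 the ring B bromide of step 7; 17 the aldehyde of step 12
Product: 20 heptasilylated target with a free C7–OH in the (7S,8R) ring B unit, via ring B aryllithium 18 (not isolated), via ring B aryltitanium triisopropoxide 19 (not isolated)
Conditions: 10 (1.3 equiv), nBuLi (1.25 equiv), THF, −78 °C; ClTi(OiPr)3, −78 to −40 °C; then 17 (1.0 equiv) in THF, −78 to −10 °C; aqueous NH4Cl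
Reagents that add atoms: none
Why: Bromine–lithium exchange on ring B of 10 gives aryllithium 18, which ClTi(OiPr)3 converts into aryltitanium triisopropoxide 19, and this weakly basic, weakly Lewis acidic aryl donor adds once to the aldehyde carbon of 17 through a four-centre transition state to forge the C1(ring B)–C7 bond. The closest known reaction type is the non-chelation-controlled 1,2-addition of organotitanium triisopropoxides to alpha-alkoxy aldehydes such as protected glyceraldehydes. No ring is closed. The new C7 stereocentre is controlled by the neighbouring C8 stereocentre: in the polar Felkin–Anh transition state the C8–O(ring C) bond lies anti to the incoming aryl group and the aryl passes the C8 hydrogen, which should give the 7,8-anti (erythro) carbinol, here (7S,8R). The step needs chemoselectivity for the aldehyde over seven silyl ethers and freedom from enolisation, from beta-elimination of the C9 silyloxy group and from C8 epimerisation; the low basicity of the titanium reagent, the inability of the Ti(OiPr)3 centre to chelate the hindered 2,6-dimethoxyphenoxy oxygen and the bulky, non-coordinating TBDPS ether at C9 should secure this.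

Step 14
Reactants: 20 the heptasilylated coupling product of step 13
Product: 21 CNP0316493.2: (7R,8S,7′R,8′S)-syringaresinol whose ring D oxygen bears C8 of a (7S,8R)-guaiacylglycerol (ring E) and whose ring C oxygen bears C8 of a (7S,8R)-arylglycerol whose ring B 4-oxygen bears C8 of a (7R,8S)-guaiacylglycerol (ring A)
Conditions: Bu4NF (excess), AcOH (1 equiv per fluoride), THF, 0 to 40 °C
Reagents that add atoms: none
Why: Fluoride cleaves all Si–O bonds (two aryl TIPS, three primary TBDPS, one TBS and one TES ether) in one global desilylation, and the acetic acid buffer should keep the medium near neutral so the benzylic carbinols neither ionise nor epimerise.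

Compound list
1 | 4-bromo-2-methoxyphenol | COc1cc(Br)ccc1O | starting material
2 | (4-bromo-2-methoxyphenoxy)triisopropylsilane | COc1cc(Br)ccc1O[Si](C(C)C)(C(C)C)C(C)C | intermediate
3 | [3-methoxy-4-(triisopropylsilyloxy)phenyl]lithium | COc1cc([Li])ccc1O[Si](C(C)C)(C(C)C)C(C)C | intermediate
4 | [3-methoxy-4-(triisopropylsilyloxy)phenyl]titanium triisopropoxide | COc1cc([Ti](OC(C)C)(OC(C)C)OC(C)C)ccc1O[Si](C(C)C)(C(C)C)C(C)C | intermediate
5 | methyl (R)-2,3-dihydroxypropanoate | COC(=O)[C@H](O)CO | starting material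
6 | methyl (R)-3-(tert-butyldiphenylsilyloxy)-2-hydroxypropanoate | COC(=O)[C@H](O)CO[Si](c1ccccc1)(c1ccccc1)C(C)(C)C | intermediate
7 | methyl (S)-2-(4-bromo-2-methoxyphenoxy)-3-(tert-butyldiphenylsilyloxy)propanoate | COC(=O)[C@@H](Oc1ccc(Br)cc1OC)CO[Si](c1ccccc1)(c1ccccc1)C(C)(C)C | intermediate
8 | (S)-2-(4-bromo-2-methoxyphenoxy)-3-(tert-butyldiphenylsilyloxy)propanal | O=C[C@@H](Oc1ccc(Br)cc1OC)CO[Si](c1ccccc1)(c1ccccc1)C(C)(C)C | intermediate
9 | (1R,2S)-2-(4-bromo-2-methoxyphenoxy)-3-(tert-butyldiphenylsilyloxy)-1-[3-methoxy-4-(triisopropylsilyloxy)phenyl]propan-1-ol | COc1cc([C@@H](O)[C@H](CO[Si](c2ccccc2)(c2ccccc2)C(C)(C)C)Oc2ccc(Br)cc2OC)ccc1O[Si](C(C)C)(C(C)C)C(C)C | intermediate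
10 | C7 TBS ether of 9 (ring B bromide with protected ring A unit) | COc1cc([C@@H](O[Si](C)(C)C(C)(C)C)[C@H](CO[Si](c2ccccc2)(c2ccccc2)C(C)(C)C)Oc2ccc(Br)cc2OC)ccc1O[Si](C(C)C)(C(C)C)C(C)C | intermediate
11 | methyl (S)-2,3-dihydroxypropanoate | COC(=O)[C@@H](O)CO | starting material
12 | methyl (S)-3-(tert-butyldiphenylsilyloxy)-2-hydroxypropanoate | COC(=O)[C@@H](O)CO[Si](c1ccccc1)(c1ccccc1)C(C)(C)C | intermediate
13 | (7R,8S,7′R,8′S)-syringaresinol | COc1cc([C@@H]2OC[C@@H]3[C@H]2CO[C@H]3c2cc(OC)c(O)c(OC)c2)cc(OC)c1O | starting material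
14 | syringaresinol bis-O-[(R)-1-(methoxycarbonyl)-2-(tert-butyldiphenylsilyloxy)ethyl] ether (bis-ester) | COC(=O)[C@@H](CO[Si](c1ccccc1)(c1ccccc1)C(C)(C)C)Oc1c(OC)cc([C@@H]2OC[C@@H]3[C@H]2CO[C@H]3c2cc(OC)c(O[C@@H](C(=O)OC)CO[Si](c3ccccc3)(c3ccccc3)C(C)(C)C)c(OC)c2)cc1OC | intermediate
15 | syringaresinol bis-O-[(R)-1-formyl-2-(tert-butyldiphenylsilyloxy)ethyl] ether (dialdehyde) | O=C[C@@H](CO[Si](c1ccccc1)(c1ccccc1)C(C)(C)C)Oc1c(OC)cc([C@@H]2OC[C@@H]3[C@H]2CO[C@H]3c2cc(OC)c(O[C@@H](C=O)CO[Si](c3ccccc3)(c3ccccc3)C(C)(C)C)c(OC)c2)cc1OC | intermediate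
16 | hydroxy aldehyde: aldehyde arm on ring C, (7S,8R) ring E unit with free C7–OH on ring D | O=C[C@@H](CO[Si](c1ccccc1)(c1ccccc1)C(C)(C)C)Oc1c(OC)cc([C@@H]2OC[C@@H]3[C@H]2CO[C@H]3c2cc(OC)c(O[C@H](CO[Si](c3ccccc3)(c3ccccc3)C(C)(C)C)[C@@H](O)c3ccc(O[Si](C(C)C)(C(C)C)C(C)C)c(OC)c3)c(OC)c2)cc1OC | intermediate
17 | C7 TES ether of 16 (aldehyde with protected ring E unit) | O=C[C@@H](CO[Si](c1ccccc1)(c1ccccc1)C(C)(C)C)Oc1c(OC)cc([C@@H]2OC[C@@H]3[C@H]2CO[C@H]3c2cc(OC)c(O[C@H](CO[Si](c3ccccc3)(c3ccccc3)C(C)(C)C)[C@@H](O[Si](CC)(CC)CC)c3ccc(O[Si](C(C)C)(C(C)C)C(C)C)c(OC)c3)c(OC)c2)cc1OC | intermediate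
18 | ring B aryllithium derived from 10 | COc1cc([C@@H](O[Si](C)(C)C(C)(C)C)[C@H](CO[Si](c2ccccc2)(c2ccccc2)C(C)(C)C)Oc2ccc([Li])cc2OC)ccc1O[Si](C(C)C)(C(C)C)C(C)C | intermediate
19 | ring B aryltitanium triisopropoxide derived from 10 | COc1cc([C@@H](O[Si](C)(C)C(C)(C)C)[C@H](CO[Si](c2ccccc2)(c2ccccc2)C(C)(C)C)Oc2ccc([Ti](OC(C)C)(OC(C)C)OC(C)C)cc2OC)ccc1O[Si](C(C)C)(C(C)C)C(C)C | intermediate
20 | heptasilylated target (two aryl TIPS, three C9 TBDPS, C7 TBS in the ring A unit, C7 TES in the ring E unit, free C7–OH in the ring B unit) | COc1cc([C@@H](O[Si](C)(C)C(C)(C)C)[C@H](CO[Si](c2ccccc2)(c2ccccc2)C(C)(C)C)Oc2ccc([C@H](O)[C@@H](CO[Si](c3ccccc3)(c3ccccc3)C(C)(C)C)Oc3c(OC)cc([C@@H]4OC[C@@H]5[C@H]4CO[C@H]5c4cc(OC)c(O[C@H](CO[Si](c5ccccc5)(c5ccccc5)C(C)(C)C)[C@@H](O[Si](CC)(CC)CC)c5ccc(O[Si](C(C)C)(C(C)C)C(C)C)c(OC)c5)c(OC)c4)cc3OC)cc2OC)ccc1O[Si](C(C)C)(C(C)C)C(C)C | intermediate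
21 | CNP0316493.2 | COc1cc([C@@H](O)[C@H](CO)Oc2ccc([C@H](O)[C@@H](CO)Oc3c(OC)cc([C@@H]4OC[C@@H]5[C@H]4CO[C@H]5c4cc(OC)c(O[C@H](CO)[C@@H](O)c5ccc(O)c(OC)c5)c(OC)c4)cc3OC)cc2OC)ccc1O | target

Total step count: 14.
Longest linear sequence: 7 steps (steps 3, 4, 5, 6, 7, 13, 14 from compound 5; equally steps 8 to 14 from compound 11).

Steps most likely to fail

Step 13 (key step). The facial selectivity at C7 may erode if a chelated transition state competes with the polar Felkin–Anh pathway, so that the carbinol is formed as a mixture of C7 epimers. The fallback sets the stereocentre by hydride delivery instead of by the carbon–carbon bond formation. It sets out from compounds 10 and 17 and comes back at compound 20. The addition is run as before, and compound 20 together with its C7 epimer, the (7R,8R) threo carbinol F1, is not separated. The mixture is oxidised with Dess–Martin periodinane and NaHCO3 in CH2Cl2 to the ring B aryl ketone F2. F2 is then reduced with Zn(BH4)2 in Et2O at −20 °C. In the Cram chelate that the strongly Lewis acidic zinc forms between the ketone oxygen and the C8 aryloxy oxygen, hydride is delivered past the C8 hydrogen, which should give the 7,8-anti carbinol 20 from both epimers.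

Step 11. The statistical mono-addition may overshoot to the bis-adduct, and the twofold alpha-aryloxy aldehyde may epimerise at C8 or lose silanol by beta-elimination during reaction and separation. The fallback moves the desymmetrisation to the stable ester stage. It sets out from compound 14 and comes back at compound 17. Compound 14 is half-reduced with iBu2AlH (1.0 equiv, CH2Cl2, −78 °C) to the aldehyde ester F3, and unreacted 14 is stable and is recycled. Aryltitanium 4 (from step 2) is added to F3 at −78 to −30 °C; it reacts with the aldehyde only, esters being inert to it, and should give the (7S,8R) hydroxy ester F4. TESCl and imidazole in CH2Cl2 convert F4 into the TES ether ester F5. iBu2AlH (1.1 equiv, CH2Cl2, −78 °C) then reduces the remaining ester of F5 to give aldehyde 17.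

Step 9. The twofold etherification at the hindered 2,6-dimethoxyphenol oxygens may be slow and incomplete, with the oxyphosphonium intermediate diverted to elimination or to alkylation of the hydrazide. The fallback replaces the redox condensation by a direct SN2 displacement. It sets out from compounds 12 and 13 and comes back at compound 14. Compound 12 is converted with Tf2O and 2,6-lutidine in CH2Cl2 at −78 °C into methyl (S)-3-(tert-butyldiphenylsilyloxy)-2-(trifluoromethylsulfonyloxy)propanoate F6. The bis-phenoxide of 13 (K2CO3, MeCN, 0 °C to rt) displaces the triflate of F6 (2.4 equiv) with inversion at both centres, which should give bis-ester 14.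

Further compounds
F1 | step 13 | C7 epimer of 20 in the ring B unit, (7R,8R) threo carbinol | COc1cc([C@@H](O[Si](C)(C)C(C)(C)C)[C@H](CO[Si](c2ccccc2)(c2ccccc2)C(C)(C)C)Oc2ccc([C@@H](O)[C@@H](CO[Si](c3ccccc3)(c3ccccc3)C(C)(C)C)Oc3c(OC)cc([C@@H]4OC[C@@H]5[C@H]4CO[C@H]5c4cc(OC)c(O[C@H](CO[Si](c5ccccc5)(c5ccccc5)C(C)(C)C)[C@@H](O[Si](CC)(CC)CC)c5ccc(O[Si](C(C)C)(C(C)C)C(C)C)c(OC)c5)c(OC)c4)cc3OC)cc2OC)ccc1O[Si](C(C)C)(C(C)C)C(C)C
F2 | step 13 | ring B aryl ketone (C7 oxo analogue of 20) | COc1cc([C@@H](O[Si](C)(C)C(C)(C)C)[C@H](CO[Si](c2ccccc2)(c2ccccc2)C(C)(C)C)Oc2ccc(C(=O)[C@@H](CO[Si](c3ccccc3)(c3ccccc3)C(C)(C)C)Oc3c(OC)cc([C@@H]4OC[C@@H]5[C@H]4CO[C@H]5c4cc(OC)c(O[C@H](CO[Si](c5ccccc5)(c5ccccc5)C(C)(C)C)[C@@H](O[Si](CC)(CC)CC)c5ccc(O[Si](C(C)C)(C(C)C)C(C)C)c(OC)c5)c(OC)c4)cc3OC)cc2OC)ccc1O[Si](C(C)C)(C(C)C)C(C)C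
F3 | step 11 | aldehyde ester: syringaresinol with one (R)-1-formyl-2-(TBDPS-oxy)ethyl and one (R)-1-(methoxycarbonyl)-2-(TBDPS-oxy)ethyl ether arm | COC(=O)[C@@H](CO[Si](c1ccccc1)(c1ccccc1)C(C)(C)C)Oc1c(OC)cc([C@@H]2OC[C@@H]3[C@H]2CO[C@H]3c2cc(OC)c(O[C@@H](C=O)CO[Si](c3ccccc3)(c3ccccc3)C(C)(C)C)c(OC)c2)cc1OC
F4 | step 11 | hydroxy ester: ester arm on ring C, (7S,8R) ring E unit with free C7–OH on ring D | COC(=O)[C@@H](CO[Si](c1ccccc1)(c1ccccc1)C(C)(C)C)Oc1c(OC)cc([C@@H]2OC[C@@H]3[C@H]2CO[C@H]3c2cc(OC)c(O[C@H](CO[Si](c3ccccc3)(c3ccccc3)C(C)(C)C)[C@@H](O)c3ccc(O[Si](C(C)C)(C(C)C)C(C)C)c(OC)c3)c(OC)c2)cc1OC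
F5 | step 11 | C7 TES ether of F4 | COC(=O)[C@@H](CO[Si](c1ccccc1)(c1ccccc1)C(C)(C)C)Oc1c(OC)cc([C@@H]2OC[C@@H]3[C@H]2CO[C@H]3c2cc(OC)c(O[C@H](CO[Si](c3ccccc3)(c3ccccc3)C(C)(C)C)[C@@H](O[Si](CC)(CC)CC)c3ccc(O[Si](C(C)C)(C(C)C)C(C)C)c(OC)c3)c(OC)c2)cc1OC
F6 | step 9 | methyl (S)-3-(tert-butyldiphenylsilyloxy)-2-(trifluoromethylsulfonyloxy)propanoate | COC(=O)[C@@H](OS(=O)(=O)C(F)(F)F)CO[Si](c1ccccc1)(c1ccccc1)C(C)(C)C
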